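**Remark on the chemistry (assumptions):** the SMILES is read as the (2S)-flavanone. Compounds 1, 2, 5, 9 and 10 are taken as purchased, and LiN(i-Pr)2 is used as a purchased solution.

## Analysis of the target

The target is a (2S)-flavanone. Ring C is a 2,3-dihydro-4H-pyran-4-one (O1, C2, C3, C4, C4a, C8a), fused along C4a–C8a to aromatic ring A (C4a, C5, C6, C7, C8, C8a), and it carries aryl ring B at C2. Ring A is a pentasubstituted phloroglucinol: acyl at C4a, free OH at C5 and C7, H at C6, a prenyl group at C8 and the ether oxygen O1 at C8a. Its alternating oxygens mark it as a folded triketide, with C5 a former ester carbon and C7 and C8a former ketones. The only stereocentre, C2, is benzylic, carries O1, lies beta to the C4 carbonyl and is attached to a para-methoxyaryl ring. It is therefore lost under base by retro-oxa-Michael opening to a chalcone, and under acid by ionisation. Ring B is an anisole whose C3' chain ends in a 1,1-disubstituted alkene that isomerises to the trisubstituted isomer under acid or metal hydrides, and the C8 prenyl group next to the free C7–OH closes to a chromane under acid. The difficulty lies in two selectivities rather than in any single bond: which of the two oxygens ortho to the acyl group becomes O1 (8-prenyl versus 6-prenyl), and the configuration at C2, which every chalcone-based route makes reversible. The feature the route exploits is the contiguous array C8a(–O1)–C8(prenyl)–C7(O)–C6–C5(O) of ring A: if ring A is closed last, between C4a and C5, on a ring C that already holds the O1–C8a bond and the C8 prenyl group, the regiochemical question is settled by constitution, no phenol needs protection, and C2 never passes through a chalcone.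

## Retrosynthetic reasoning

**Ring A, bond C4a–C5 (16 to 14).** Ring A is cut between C4a and C5, the bond that chalcone synthase makes last. This leads back through the keto tautomer 15 to 14, a chiral dihydropyranone that carries at C8a a prenylated beta-keto ester chain. The cut is placed here because 14 already contains O1–C8a, C8–prenyl and the C2 stereocentre, so the forward Claisen condensation can give only the 8-prenyl isomer and delivers the 5- and 7-hydroxyls free. The forward step must acylate C4a with the C5 ester and aromatise without opening ring C.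

**Ring C, bonds O1–C8a and C4–C4a (14 to 8 and 11).** The enol ether bond O1–C8a is cut to the hemiketal 13 and the open chain 12, a silyl-protected delta-hydroxy tetracarbonyl compound. In 12 the only carbonyl within six-ring reach of the C2 oxygen is C8a, so the cyclodehydration has no regiochemical choice. The chain 12 is then cut between C4 and C4a into the Weinreb amide 8 (C2, C3, C4 and ring B) and the triketide 11 (C4a, C8a, C8 with its prenyl group, C7, C6, C5). The forward reaction is acylation of the terminal carbanion of the trianion of 11, the most reactive site of the polyanion, by an amide that cannot over-add.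

**Prenyl at C8 (11 to 9 and 10).** The C8–prenyl bond is cut to methyl 3,5-dioxohexanoate 9 and prenyl bromide 10. C8 is the methylene between the two ketones of 9 and its most acidic position, so the prenyl group goes in at the stage where its position is decided by pKa and not by the substitution pattern of an aromatic ring.

**Stereocentre C2 (8 to 7 to 6).** The silyl ether 8 comes from carbinol 7, and 7 from the aryl ketone 6 by asymmetric transfer hydrogenation. The C2–O bond made here is never broken again, so the configuration set in this step is the configuration of 16.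

**Ring B fragment (6 to 4 and 5; 4 to 1 and 2).** The beta-keto amide 6 is cut at the aryl ketone into benzoate 4 and acetamide 5 (crossed Claisen). Ester 4 is cut at the aryl–CH2 bond into bromide 1 and the alkylzinc 3 made from bromide 2 (Negishi coupling), which places the 3-methylbut-3-enyl chain as a terminal alkene without any acid or base that could move the double bond.

## Alternatives that were turned down

**Alternative 1:** the textbook disconnection cuts O1–C2 and C3–C1'-side carbon. A Claisen–Schmidt condensation would assemble chalcone A1 (in O-protected form), and an enantioselective intramolecular oxa-Michael addition would close ring C. It was turned down for three reasons. A1 has two hydroxyls ortho to the acyl group, so closure gives the target or its 6-prenyl isomer A2, and telling them apart needs selective acetal protection on a prenylated ring. Each acetal must later be removed with acid in the presence of two acid-sensitive alkenes and an ionisable C2. The oxa-Michael step is reversible for 5-oxygenated flavanones, so the configuration at C2 rests on a kinetic selectivity that the product can lose, and the catalysts that work best need an activating ester at C3 that costs two further steps.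

**Alternative 2:** the C2–C1' bond is cut. The forward key step is an asymmetric conjugate addition of boronic acid A4 to chromone A3 (a rhodium–chiral diene or a cationic divalent palladium–pyridine-oxazoline catalyst). This sets C2 well but moves the 6/8 regiochemical problem unchanged into the synthesis of A3. It also needs both phenols protected, because a free 5-OH chelates the carbonyl and a peri 5-alkoxy group lowers acceptor reactivity, and the acetals must again be removed with acid at the end. A divalent palladium aryl intermediate can also engage the 1,1-disubstituted alkene in an oxidative Heck reaction. The step count is not lower than that of the chosen route.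

**Alternative 3:** the C8–prenyl bond is cut last. The forward key step is a para-Claisen–Cope rearrangement of the 5-O-prenyl ether A5 (heat or Eu(fod)3), which moves the prenyl group from O5 through C6 to C8. It was turned down because it presupposes an enantioenriched 5,7-dihydroxyflavanone and so inherits the stereochemical problem of Alternative 1. It adds protection of O7, a forced alkylation of the hydrogen-bonded O5, the rearrangement and a deprotection. The first [3,3] shift lands on C6, which carries a hydrogen and can tautomerise to A6 before the Cope step. Heat or a Lewis acid on a 5-hydroxyflavanone also invites ring opening, with loss of configuration and 6/8 scrambling.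

Key step: step 7

## Route

Step 1
Reactants: 1 methyl 3-bromo-4-methoxybenzoate; 2 4-bromo-2-methylbut-1-ene
Product: 4 methyl 4-methoxy-3-(3-methylbut-3-en-1-yl)benzoate, via (3-methylbut-3-en-1-yl)zinc bromide 3 (not isolated)
Conditions: 2, Zn dust (activated with I2), LiCl, THF, 50 °C; then 1, Pd(OAc)2 (2 mol%), SPhos (4 mol%), THF, rt to 40 °C
Reagents that add atoms: none
Why: Negishi sp2–sp3 coupling; the alkylzinc halide tolerates the ester, and the bulky biarylphosphine should make reductive elimination faster than beta-hydride elimination, so the chain arrives as the terminal alkene.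

Step 2
Reactants: 4 methyl 4-methoxy-3-(3-methylbut-3-en-1-yl)benzoate; 5 N-methoxy-N-methylacetamide
Product: 6 N-methoxy-3-[4-methoxy-3-(3-methylbut-3-en-1-yl)phenyl]-N-methyl-3-oxopropanamide
Conditions: 5 (1.2 equiv), LiN(i-Pr)2 (2.4 equiv), THF, −78 °C; then 4, −78 to −20 °C; aq. NH4Cl
Reagents that add atoms: none
Why: crossed Claisen condensation of the amide enolate with a non-enolisable aryl ester; the second equivalent of base holds the product as its enolate and drives the equilibrium.

Step 3
Reactants: 6 N-methoxy-3-[4-methoxy-3-(3-methylbut-3-en-1-yl)phenyl]-N-methyl-3-oxopropanamide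
Product: 7 (3S)-3-hydroxy-N-methoxy-3-[4-methoxy-3-(3-methylbut-3-en-1-yl)phenyl]-N-methylpropanamide
Conditions: RuCl[(S,S)-TsDPEN](p-cymene) (1 mol%), HCO2H/Et3N (5:2), DMF, 30 °C
Reagents that add atoms: none
Why: Noyori asymmetric transfer hydrogenation of an aryl ketone; the (S,S)-ligand should deliver hydride to the same face as in acetophenone, which here is the (S)-carbinol (O > aryl > CH2), and the outer-sphere mechanism leaves the alkene and the N–O bond untouched.

Step 4
Reactants: 7 (3S)-3-hydroxy-N-methoxy-3-[4-methoxy-3-(3-methylbut-3-en-1-yl)phenyl]-N-methylpropanamide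
Product: 8 (3S)-N-methoxy-3-[4-methoxy-3-(3-methylbut-3-en-1-yl)phenyl]-N-methyl-3-[(triethylsilyl)oxy]propanamide
Conditions: Et3SiCl, imidazole, CH2Cl2, 0 °C to rt
Reagents that add atoms: chlorotriethylsilane, CC[Si](Cl)(CC)CC
Why: standard silylation of a secondary alcohol; it removes the acidic OH and the retro-aldol pathway before the polyanion step, and the silyl group falls off under the mild acid that closes ring C.

Step 5
Reactants: 9 methyl 3,5-dioxohexanoate; 10 1-bromo-3-methylbut-2-ene
Product: 11 methyl 4-acetyl-7-methyl-3-oxooct-6-enoate (racemic at C4, largely enolised)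
Conditions: K2CO3 (1.1 equiv), acetone, 0 °C to rt
Reagents that add atoms: none
Why: C-alkylation of a 1,3-diketone enolate; the methylene between the two ketones is the most acidic site of 9, so the monoanion should form and react there with the allylic bromide by SN2.

Step 6
Reactants: 11 methyl 4-acetyl-7-methyl-3-oxooct-6-enoate; 8 (3S)-N-methoxy-3-[4-methoxy-3-(3-methylbut-3-en-1-yl)phenyl]-N-methyl-3-[(triethylsilyl)oxy]propanamide
Product: 14 methyl 4-{(2S)-2-[4-methoxy-3-(3-methylbut-3-en-1-yl)phenyl]-4-oxo-3,4-dihydro-2H-pyran-6-yl}-7-methyl-3-oxooct-6-enoate, via open-chain triketo ester 12 (not isolated), via cyclic hemiketal 13 (not isolated)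
Conditions: 11 (1.5 equiv), LiN(i-Pr)2 (4.6 equiv), THF, 0 °C; then 8, −78 to −20 °C; AcOH, −78 °C; crude product: aq. HF, MeCN, 0 °C to rt
Reagents that add atoms: none
Why: polyanion Claisen acylation, in which the terminal (last-formed, most nucleophilic) carbanion of the trianion of 11 attacks the Weinreb amide and the chelated tetrahedral adduct survives until the quench; HF then removes the silyl group, the freed C2 hydroxyl adds to C8a, the only carbonyl within six-ring reach, and dehydration gives the vinylogous ester without breaking the C2–O bond.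

Step 7
Reactants: 14 methyl 4-{(2S)-2-[4-methoxy-3-(3-methylbut-3-en-1-yl)phenyl]-4-oxo-3,4-dihydro-2H-pyran-6-yl}-7-methyl-3-oxooct-6-enoate
Product: 16 (2S)-5,7-dihydroxy-2-[4-methoxy-3-(3-methylbut-3-en-1-yl)phenyl]-8-(3-methylbut-2-en-1-yl)-2,3-dihydro-4H-chromen-4-one, via triketone tautomer 15 (not isolated)
Conditions: DBU (3 equiv), MeCN (dilute), 0 °C to rt; aq. NaH2PO4 (pH 5), 0 °C
Reagents that add atoms: none
Why: DBU reversibly deprotonates 14 at C8–H (alpha to the C7 ketone and vinylogous to C4=O) to give an extended enolate whose alpha carbon C4a attacks the C5 ester carbonyl; loss of methoxide gives trione 15, which enolises twice to the aromatic ring A of 16 and is held as its phenoxide. This is an intramolecular Claisen (Dieckmann-type) condensation, and its closest known relative is the base-mediated Claisen cyclisation of 3,5,7-trioxo esters to acylphloroglucinols, the laboratory version of the chalcone-synthase fold; here one of the three ketones (C8a) is masked as the cyclic enol ether of ring C. Ring A closes by a 6-(enolexo)-exo-trig attack, with aromatisation as the irreversible driving force. No new stereocentre is formed: C2 is carried through untouched, and the C8 epimers and enol forms of 14 converge on the same sp2 carbon. Chemoselectivity is structural, because aldol attack of C6 on C4 would give a bridged bicycle with a bridgehead alkene, O-acylation would need an eight-membered ring, and O1 is an ether that cannot lactonise. Regiochemistry is constitutional, because O1–C8a and C8–prenyl are already bonded, so only the 8-prenyl isomer can form. The step needs retention at C2: with more than one equivalent of a non-nucleophilic base in an aprotic solvent both 14 and 16 exist as vinylogous enolates in which C4 is no longer a free ketone, so C3–H is not acidic and retro-oxa-Michael opening should be suppressed, and the cold buffered quench keeps strong acid away from the two alkenes.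

## Compound list

1 | methyl 3-bromo-4-methoxybenzoate | COC(=O)c1ccc(OC)c(Br)c1 | starting material
2 | 4-bromo-2-methylbut-1-ene | C=C(C)CCBr | starting material
3 | (3-methylbut-3-en-1-yl)zinc bromide | C=C(C)CC[Zn]Br | intermediate
4 | methyl 4-methoxy-3-(3-methylbut-3-en-1-yl)benzoate | COC(=O)c1ccc(OC)c(CCC(C)=C)c1 | intermediate
5 | N-methoxy-N-methylacetamide | CC(=O)N(C)OC | starting material
6 | N-methoxy-3-[4-methoxy-3-(3-methylbut-3-en-1-yl)phenyl]-N-methyl-3-oxopropanamide | CON(C)C(=O)CC(=O)c1ccc(OC)c(CCC(C)=C)c1 | intermediate
7 | (3S)-3-hydroxy-N-methoxy-3-[4-methoxy-3-(3-methylbut-3-en-1-yl)phenyl]-N-methylpropanamide | C=C(C)CCc1cc([C@@H](O)CC(=O)N(C)OC)ccc1OC | intermediate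
8 | (3S)-N-methoxy-3-[4-methoxy-3-(3-methylbut-3-en-1-yl)phenyl]-N-methyl-3-[(triethylsilyl)oxy]propanamide | C=C(C)CCc1cc([C@@H](O[Si](CC)(CC)CC)CC(=O)N(C)OC)ccc1OC | intermediate
9 | methyl 3,5-dioxohexanoate | COC(=O)CC(=O)CC(C)=O | starting material
10 | 1-bromo-3-methylbut-2-ene | CC(C)=CCBr | starting material
11 | methyl 4-acetyl-7-methyl-3-oxooct-6-enoate | COC(=O)CC(=O)C(CC=C(C)C)C(C)=O | intermediate
12 | methyl (9S)-9-[4-methoxy-3-(3-methylbut-3-en-1-yl)phenyl]-4-(3-methylbut-2-en-1-yl)-3,5,7-trioxo-9-[(triethylsilyl)oxy]nonanoate | C=C(C)CCc1cc([C@@H](O[Si](CC)(CC)CC)CC(=O)CC(=O)C(CC=C(C)C)C(=O)CC(=O)OC)ccc1OC | intermediate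
13 | methyl 4-{(6S)-2-hydroxy-6-[4-methoxy-3-(3-methylbut-3-en-1-yl)phenyl]-4-oxooxan-2-yl}-7-methyl-3-oxooct-6-enoate | C=C(C)CCc1cc([C@@H]2CC(=O)CC(O)(C(CC=C(C)C)C(=O)CC(=O)OC)O2)ccc1OC | intermediate
14 | methyl 4-{(2S)-2-[4-methoxy-3-(3-methylbut-3-en-1-yl)phenyl]-4-oxo-3,4-dihydro-2H-pyran-6-yl}-7-methyl-3-oxooct-6-enoate | C=C(C)CCc1cc([C@@H]2CC(=O)C=C(C(CC=C(C)C)C(=O)CC(=O)OC)O2)ccc1OC | intermediate
15 | (2S)-2-[4-methoxy-3-(3-methylbut-3-en-1-yl)phenyl]-8-(3-methylbut-2-en-1-yl)-2,3,4a,6-tetrahydrochromene-4,5,7-trione | C=C(C)CCc1cc([C@@H]2CC(=O)C3C(=O)CC(=O)C(CC=C(C)C)=C3O2)ccc1OC | intermediate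
16 | (2S)-5,7-dihydroxy-2-[4-methoxy-3-(3-methylbut-3-en-1-yl)phenyl]-8-(3-methylbut-2-en-1-yl)-2,3-dihydro-4H-chromen-4-one | C=C(C)CCc1cc([C@@H]2CC(=O)c3c(O)cc(O)c(CC=C(C)C)c3O2)ccc1OC | target

## Step count and risk

Total step count: 7. Longest linear sequence: 6 (steps 1, 2, 3, 4, 6, 7); step 5 is a one-step branch.

**Step 7 (key step).** Two processes are most likely to go wrong. The Claisen closure may be slow, because the beta-keto ester is mostly present as its own enolate and is then a poor acyl donor. Prolonged exposure to base may open ring C by retro-oxa-Michael elimination, with loss of configuration at C2 and reclosure through the other oxygen. Fallback, which replaces the base-driven ester acylation by a base-free thermal acylketene closure; it sets out from 8 and comes back at 16. 2,2,6-Trimethyl-4H-1,3-dioxin-4-one is acetylated at its gamma carbon (LiN(SiMe3)2, AcCl, THF, −78 °C) to 2,2-dimethyl-6-(2-oxopropyl)-4H-1,3-dioxin-4-one F1. F1 is alkylated with 10 at its doubly activated methylene (K2CO3, acetone) to give 2,2-dimethyl-6-(6-methyl-2-oxohept-5-en-3-yl)-4H-1,3-dioxin-4-one F2. The dianion of F2 (LiN(i-Pr)2, 2.2 equiv) is acylated at its methyl carbon by 8, and aqueous HF in MeCN then gives 6-{1-[(2S)-2-[4-methoxy-3-(3-methylbut-3-en-1-yl)phenyl]-4-oxo-3,4-dihydro-2H-pyran-6-yl]-4-methylpent-3-en-1-yl}-2,2-dimethyl-4H-1,3-dioxin-4-one F3. Heating F3 in dilute toluene at 110 °C should expel acetone and give the acylketene 4-{(2S)-2-[4-methoxy-3-(3-methylbut-3-en-1-yl)phenyl]-4-oxo-3,4-dihydro-2H-pyran-6-yl}-7-methyl-3-oxoocta-1,6-dien-1-one F4. Its ketene carbon is far more electrophilic than the methyl ester and is expected to be captured by C4a (directly, or by six-electron electrocyclisation of its dienol form), giving 16 after tautomerisation. Dioxinone thermolysis and intramolecular capture of the acylketene are established; capture by this vinylogous-ester carbon is the extrapolation.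

**Step 6.** The strongly basic trianion may deprotonate 8 alpha to the amide instead of adding to it, which leads to beta-elimination of the silyloxy group. In the acid stage, the open chain may also cyclise through an enol oxygen to a pyranone before the C2 hydroxyl is freed. Fallback from 8, back at 12: i-Bu2AlH (CH2Cl2, −78 °C) reduces the Weinreb amide to (3S)-3-[4-methoxy-3-(3-methylbut-3-en-1-yl)phenyl]-3-[(triethylsilyl)oxy]propanal F5. Aldol addition of the trianion of 11 to this aldehyde, which should outrun enolisation, gives methyl (9S)-7-hydroxy-9-[4-methoxy-3-(3-methylbut-3-en-1-yl)phenyl]-4-(3-methylbut-2-en-1-yl)-3,5-dioxo-9-[(triethylsilyl)oxy]nonanoate F6 as a mixture of carbinol epimers. Oxidation with Dess–Martin periodinane (NaHCO3, CH2Cl2, 0 °C) gives 12, which is treated with aqueous HF as in step 6.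

**Step 2.** The lithium enolate of 5 may decompose (loss of formaldehyde from the N-methoxy group) before the electron-rich, sluggish benzoate is acylated. Fallback from 4, back at 7: Claisen condensation of 4 with ethyl acetate (LiN(SiMe3)2, THF, −40 °C) gives ethyl 3-[4-methoxy-3-(3-methylbut-3-en-1-yl)phenyl]-3-oxopropanoate F7. Transfer hydrogenation under the conditions of step 3 gives ethyl (3S)-3-hydroxy-3-[4-methoxy-3-(3-methylbut-3-en-1-yl)phenyl]propanoate F8. Aminolysis with MeNH(OMe)·HCl and i-PrMgCl (THF, −20 °C) then gives 7.

**Step 5.** Alkylation may be unselective: attack at the ester-flanked methylene, O-alkylation or double alkylation. Fallback from 10, back at 11, in which the position of the prenyl group is fixed by dianion chemistry and not by relative acidity: the dianion of methyl acetoacetate (NaH, then n-BuLi, THF, 0 °C) is alkylated at its terminal carbon with 10 to give methyl 7-methyl-3-oxooct-6-enoate F9. The dianion of F9 (LiN(i-Pr)2, 2.2 equiv) is then acetylated at C4 with 5 to give 11.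

## Further compounds

F1 | step 7 | 2,2-dimethyl-6-(2-oxopropyl)-4H-1,3-dioxin-4-one | CC(=O)CC1=CC(=O)OC(C)(C)O1
F2 | step 7 | 2,2-dimethyl-6-(6-methyl-2-oxohept-5-en-3-yl)-4H-1,3-dioxin-4-one | CC(=O)C(CC=C(C)C)C1=CC(=O)OC(C)(C)O1
F3 | step 7 | 6-{1-[(2S)-2-[4-methoxy-3-(3-methylbut-3-en-1-yl)phenyl]-4-oxo-3,4-dihydro-2H-pyran-6-yl]-4-methylpent-3-en-1-yl}-2,2-dimethyl-4H-1,3-dioxin-4-one | C=C(C)CCc1cc([C@@H]2CC(=O)C=C(C(CC=C(C)C)C3=CC(=O)OC(C)(C)O3)O2)ccc1OC
F4 | step 7 | 4-{(2S)-2-[4-methoxy-3-(3-methylbut-3-en-1-yl)phenyl]-4-oxo-3,4-dihydro-2H-pyran-6-yl}-7-methyl-3-oxoocta-1,6-dien-1-one | C=C(C)CCc1cc([C@@H]2CC(=O)C=C(C(CC=C(C)C)C(=O)C=C=O)O2)ccc1OC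
F5 | step 6 | (3S)-3-[4-methoxy-3-(3-methylbut-3-en-1-yl)phenyl]-3-[(triethylsilyl)oxy]propanal | C=C(C)CCc1cc([C@@H](O[Si](CC)(CC)CC)CC=O)ccc1OC
F6 | step 6 | methyl (9S)-7-hydroxy-9-[4-methoxy-3-(3-methylbut-3-en-1-yl)phenyl]-4-(3-methylbut-2-en-1-yl)-3,5-dioxo-9-[(triethylsilyl)oxy]nonanoate | C=C(C)CCc1cc([C@@H](O[Si](CC)(CC)CC)CC(O)CC(=O)C(CC=C(C)C)C(=O)CC(=O)OC)ccc1OC
F7 | step 2 | ethyl 3-[4-methoxy-3-(3-methylbut-3-en-1-yl)phenyl]-3-oxopropanoate | CCOC(=O)CC(=O)c1ccc(OC)c(CCC(C)=C)c1
F8 | step 2 | ethyl (3S)-3-hydroxy-3-[4-methoxy-3-(3-methylbut-3-en-1-yl)phenyl]propanoate | C=C(C)CCc1cc([C@@H](O)CC(=O)OCC)ccc1OC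
F9 | step 5 | methyl 7-methyl-3-oxooct-6-enoate | COC(=O)CC(=O)CCC=C(C)C
A1 | alternative 1 | (E)-1-[2,4,6-trihydroxy-3-(3-methylbut-2-en-1-yl)phenyl]-3-[4-methoxy-3-(3-methylbut-3-en-1-yl)phenyl]prop-2-en-1-one | C=C(C)CCc1cc(/C=C/C(=O)c2c(O)cc(O)c(CC=C(C)C)c2O)ccc1OC
A2 | alternative 1 | (2S)-5,7-dihydroxy-2-[4-methoxy-3-(3-methylbut-3-en-1-yl)phenyl]-6-(3-methylbut-2-en-1-yl)-2,3-dihydro-4H-chromen-4-one | C=C(C)CCc1cc([C@@H]2CC(=O)c3c(O)c(CC=C(C)C)c(O)cc3O2)ccc1OC
A3 | alternative 2 | 5,7-bis(methoxymethoxy)-8-(3-methylbut-2-en-1-yl)-4H-chromen-4-one | O=c1ccoc2c(CC=C(C)C)c(OCOC)cc(OCOC)c12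
A4 | alternative 2 | [4-methoxy-3-(3-methylbut-3-en-1-yl)phenyl]boronic acid | C=C(C)CCc1cc(B(O)O)ccc1OC
A5 | alternative 3 | (2S)-2-[4-methoxy-3-(3-methylbut-3-en-1-yl)phenyl]-5-[(3-methylbut-2-en-1-yl)oxy]-4-oxo-3,4-dihydro-2H-chromen-7-yl acetate | C=C(C)CCc1cc([C@@H]2CC(=O)c3c(OCC=C(C)C)cc(OC(C)=O)cc3O2)ccc1OC
A6 | alternative 3 | (2S)-5-hydroxy-2-[4-methoxy-3-(3-methylbut-3-en-1-yl)phenyl]-6-(2-methylbut-3-en-2-yl)-4-oxo-3,4-dihydro-2H-chromen-7-yl acetate | C=C(C)CCc1cc([C@@H]2CC(=O)c3c(O)c(C(C)(C)C=C)c(OC(C)=O)cc3O2)ccc1OC
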